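Of the 4 questions on this flask, the end and the conversion turn on one fraction, z, the part of the Z charge still free at 8.0 h, while J and Q tell how the Z that has reacted is split: by the proposed steps, Z and D form E reversibly, E gives D and J, and Z with J gives Q.

| setting | larch | flask |
|---|---|---|
| Z | 1 M | 1.0 M |
| D | 0.73 mM | 0.73 mM |
| remark | the very flask that is asked about, followed so far |  |
| time |  | 8.0 h |

larch run (percent of the Z charged)

| time / min | Z / % | J / % | Q / % |
|---|---|---|---|
| 6.00 | 78 | 24 | 6 |
| 12.0 | 49 | 34 | 16 |
| 25.0 | 19 | 42 | 31 |
| 50.0 | 6 | 53 | 43 |
| 80.0 | 0 | 55 | 45 |

(each reading ± 2 percentage points)

- percent here means Z units held: one Q counts as two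
- the earlier runs were read with a standard deviation of 2 percentage points
- steps that have been proposed: Z + D <-> E; E -> D + J; Z + J -> Q
- the reaction counts as stopped when no species that holds the Z changes by six tenths of a point or more over the second half of the time

1. why nothing more happens at 8.0 h, or that something still does (no working catalyst is left / forward and back rates have come level / it is still moving / all of Z has reacted)
2. part of the Z gone at 8.0 h
3. the J standing at 8.0 h, as a percentage of the Z charged
4. the Q standing at 8.0 h, as a percentage of the Z charged

The first thing to find is which concentration sets the order of the rate. If Z kept D bound as E, the rate would stay constant and z would fall on a straight line, and the reading of 19% at 25.0 min would then put the end of Z at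

straight-line end = 30.9 min

but the flask still reads 6% at the later time 50.0 min. If D stays mostly free, its concentration is nearly constant and the rate follows z (pseudo-first-order), so equal stretches of time multiply z by the same factor. A second stretch of 25.0 min then squares the reading:

z at 50.0 min = 3.61%

This stands 2.4 percentage points below the reading of 6%, with readings scattering by 2 points, while the straight line, having ended before that time, misses the reading by its whole 6%, so the reckoning takes z as roughly first order.

The quantity to carry is the half-life of z, the time in which the free fraction of Z halves, read from the same point and so carrying its scatter, 10.4 min. Then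

half-lives in the flask = 8.0 h / 10.4 min = 46.0

Already at 80.0 min this rule leaves z at 0.492%, so the reckoning here expects Z to have reacted by 8.0 h and takes J and Q from the readings at 80.0 min, 55% and 45%.

The forecast, reasoning that “Both J and Q need Z to form”, gives all of Z has reacted, conversion 100%, J 55% and Q 45%.

The flask gives all of Z has reacted, conversion 100%, J 54.8% and Q 45.2%.

    Z + D ⇌ E (K = 0.500 L mol⁻¹, k = 200 L mol⁻¹ min⁻¹)
    E → D + J (k = 240 min⁻¹)
    Z + J → Q (k = 0.0470 L mol⁻¹ min⁻¹)

A neighbour flask with 4.4 × 10⁻⁴ M of D, its half-life stretched in proportion to 17.3 min, still counts 27.7 half-lives and holds Z 0% at 8.00 h, but with J 42.9% and Q 57.1%. In the flask itself, the half-life gives z 4.12% at 0.800 h, where Z stands at 3.69%. Over the second half of the time the largest change is 0 points. Ten times the time changes nothing: at 80.0 h J stands at 54.8% and Q at 45.2%.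

The data were generated by integration on assumed constants; scatter was added.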